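The readings are simulated from invented constants; scatter was added.

At the first reading, 0.417 h, the grey run already held 37.8% target and the red run 31.4%; red, with 0.15 M of protic impurity against 0.067 M, held less. I read those first moments as a contest for starting material, which either converted to intermediate and on to target or was quenched by protic impurity. By 2.00 h target had sunk to 36.1% in grey and 27.7% in red, so I took the middle of each run as target, formed ahead of isomer of the product under kinetic control, giving way to thermodynamic control. At 40.0 h the two runs stood at 35.9% and 27.3%, with a reading scatter of 0.3 percentage points.

| flask | starting material | protic impurity | remark | time |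
|---|---|---|---|---|
| grey | 0.20 M | 0.067 M | run made earlier |  |
| red | 0.20 M | 0.15 M | run made earlier |  |
| flask | 0.20 M | 0.100 M |  | 2.0 d |

| run | time / h | target / % |
|---|---|---|
| grey | 0.417 | 37.8 |
| grey | 2.00 | 36.1 |
| grey | 8.00 | 35.4 |
| grey | 40.0 | 35.9 |
| red | 0.417 | 31.4 |
| red | 2.00 | 27.7 |
| red | 8.00 | 27.5 |
| red | 40.0 | 27.3 |

(scatter of a reading: 0.3 percentage points)

1. when, up to 2.0 d, the flask holds most target
2. the amount of target, in percent of the starting material charged, at that time

If quench rate grows with c(protic impurity) while conversion does not, and if c(protic impurity) stays at its charge, the final target times the sum of c(protic impurity) and a fixed concentration stays constant; c(protic impurity) does fall as quench runs, so I used this only as a fitted approximation, at a charge of 0.20 M of starting material. I called that concentration the break-even impurity, the c(protic impurity) at which quench and conversion take equal shares, and the two end readings gave 0.196 M. For the flask, at 0.100 M, I reckoned a plateau of 31.9%. The same rule on the first readings gave 0.340 M and 35.0% for the flask at 0.417 h, my figure for its peak. The forecast put the peak at 35.3% and 0.35 h, adding that “the timing is poorly constrained because no earlier readings exist”.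

    starting material → intermediate (k = 0.00110 s⁻¹)
    intermediate ⇌ target (K = 7.30, k = 0.0130 s⁻¹)
    intermediate ⇌ isomer of the product (K = 7.90, k = 0.00440 s⁻¹)
    starting material + protic impurity → quenched substrate (k = 0.00680 M⁻¹ s⁻¹)
    starting material + target ⇌ idle adduct, settled at all times (K = 14.0 M⁻¹)

The flask peaked at 35.9% at 0.598 h, later than forecast, and ended with 31.9% target against my plateau of 31.9%, with 42% of its protic impurity left rather than the full charge of my approximation. Conversion alone halves starting material in 0.175 h, and quench alone, at charged concentrations, in 0.28 h, a slower path; quenched substrate ended at 29.2%. For the neighbour with 0.25 M of protic impurity, the break-even impurity gives 21.2%, and that flask ended with 20.7% target.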